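The tetrahydrofuran ring is cut at C4–C5 and at C2–C3. This leaves the C5–O1–C2 ether bridge as a non-stabilised carbonyl ylide and C3–C4 as an alkene. Because the C3 hydroxymethyl and C4 benzyl groups are cis, they are tied back into a temporary ring, an (S)-γ-aryl butenolide: its carbonyl group activates and polarises the alkene, and its benzylic stereocentre steers the facial approach. One (3+2) cycloaddition of the ylide, released from an α-chlorobenzyl silylmethyl ether, thus builds the ring, two C–C bonds and all three stereocentres. Hydrogenolysis then opens the temporary ring and erases the controlling centre; borane reduction ends the route.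

Key step: step 4

Assumption: the (S,S)-ProPhenol zinc catalyst is taken to deliver the acetylide to the Si face of aryl aldehydes. If the sense is the opposite, the equally available (R,R)-ligand is used and nothing else changes. O1 and C2 to C5 denote the tetrahydrofuran atoms of the target (C2 aryl, C3 CH2OH, C4 benzyl).

Step 1
Reactants: 1 4-(benzyloxy)-3-methoxybenzaldehyde; 2 methyl propiolate
Product: 4 methyl (4R)-4-[4-(benzyloxy)-3-methoxyphenyl]-4-hydroxybut-2-ynoate, via methylzinc propiolate 3 (not isolated)
Conditions: (S,S)-ProPhenol (20 mol %), Me2Zn (3 equiv), 2 (3 equiv), toluene, 0 to 4 °C; aq NH4Cl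
Reagents that add atoms: none
Why: Catalytic asymmetric alkynylation of an aryl aldehyde by a dinuclear zinc ProPhenol complex, whose chiral pocket delivers the zinc acetylide to the Si face of the aldehyde and so sets the (R)-carbinol centre.

Step 2
Reactants: 4 methyl (4R)-4-[4-(benzyloxy)-3-methoxyphenyl]-4-hydroxybut-2-ynoate
Product: 6 (5S)-5-[4-(benzyloxy)-3-methoxyphenyl]furan-2(5H)-one, via (Z)-hydroxy enoate 5 (not isolated)
Conditions: H2 (1 atm), 5% Pd/CaCO3 poisoned with Pb(OAc)2, quinoline (cat), EtOAc, rt; then silica gel, CH2Cl2, rt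
Reagents that add atoms: none
Why: Lindlar semihydrogenation gives the cis-enoate, whose hydroxyl group sits next to the ester and lactonises spontaneously, while the carbinol centre is untouched (the descriptor changes from R to S only because the CIP ranks change).

Step 3
Reactants: 7 3,4-dimethoxybenzaldehyde; 8 (trimethylsilyl)methanol
Product: 9 {[chloro(3,4-dimethoxyphenyl)methoxy]methyl}trimethylsilane (racemic)
Conditions: dry HCl gas, anhydrous CaCl2, CH2Cl2, −20 to 0 °C; filtered, evaporated cold, used crude
Reagents that add atoms: hydrogen chloride, Cl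
Why: Classical α-chloro ether synthesis (hemiacetal formation, then chloride capture of the aryl-stabilised oxocarbenium ion), in which the new centre forms racemic and this is harmless because it is planarised in step 4.

Step 4
Reactants: 6 (5S)-5-[4-(benzyloxy)-3-methoxyphenyl]furan-2(5H)-one; 9 {[chloro(3,4-dimethoxyphenyl)methoxy]methyl}trimethylsilane
Product: 11 (3S,3aR,6S,6aS)-3-[4-(benzyloxy)-3-methoxyphenyl]-6-(3,4-dimethoxyphenyl)tetrahydro-1H,3H-furo[3,4-c]furan-1-one, via carbonyl ylide 10 (not isolated)
Conditions: CsF (4 equiv, flame-dried), MeCN, 0 °C to rt, 9 (2.5 equiv) added over 4 h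
Reagents that add atoms: none
Why: Fluoride attacks silicon in 9 while chloride leaves the veratryl-stabilised benzylic carbon (silicon-based 1,3-elimination), which releases the non-stabilised carbonyl ylide 10, a 4π C–O–C dipole that adds to the C3=C4 alkene of 6 in a concerted but asynchronous suprafacial (3+2) cycloaddition. The closest known reaction type is the CsF-induced generation of carbonyl ylides from α-chloroalkyl (trimethylsilyl)methyl ethers and their trapping by acrylates, maleates and related electron-poor alkenes to give tetrahydrofurans. The tetrahydrofuran ring closes intermolecularly by union of both ylide termini with the alkene (CH2 to the lactone β-carbon, ArCH to the α-carbon), so no stepwise 5-endo-trig closure is needed and the new ring emerges cis-fused to the lactone. C4 is set by approach anti to the C5 aryl group of the butenolide, C3 follows from suprafacial addition to the ring-locked cis-alkene, and C2 follows from exo approach of the E-configured ylide, which keeps the ylide oxygen and the veratryl group on the convex face away from the lactone ring. The step needs regioselectivity, and matched polarity secures it: the electron-rich veratryl group holds the positive charge on its own carbon and leaves the largest HOMO coefficient on the CH2 terminus, which pairs with the largest LUMO coefficient at the β-carbon. Excess 9, slow addition and the low solubility of CsF keep the medium only weakly basic so that cycloaddition should outrun γ-deprotonation of 6, and any C2-endo isomer can be equilibrated with acid at this benzylic ether carbon to the more stable exo isomer.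

Step 5
Reactants: 11 (3S,3aR,6S,6aS)-3-[4-(benzyloxy)-3-methoxyphenyl]-6-(3,4-dimethoxyphenyl)tetrahydro-1H,3H-furo[3,4-c]furan-1-one
Product: 13 (2S,3S,4R)-2-(3,4-dimethoxyphenyl)-4-(4-hydroxy-3-methoxybenzyl)tetrahydrofuran-3-carboxylic acid, via phenol lactone 12 (not isolated)
Conditions: H2 (1 atm), 10% Pd/C, EtOAc–AcOH (4:1), rt, stopped after uptake of 2 equiv H2
Reagents that add atoms: none
Why: Benzylic hydrogenolysis removes the O-benzyl group first, and the resulting p-hydroxybenzylic C–O bond with its carboxylate leaving group should then cleave much faster than the C2–O1 ether bond at the veratryl ring, which erases the sacrificial stereocentre and leaves C2, C3 and C4 untouched.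

Step 6
Reactants: 13 (2S,3S,4R)-2-(3,4-dimethoxyphenyl)-4-(4-hydroxy-3-methoxybenzyl)tetrahydrofuran-3-carboxylic acid
Product: 14 [(2S,3R,4R)-2-(3,4-dimethoxyphenyl)-4-(4-hydroxy-3-methoxybenzyl)tetrahydrofuran-3-yl]methanol
Conditions: BH3·THF (4 equiv), THF, 0 °C to rt; aq NH4Cl
Reagents that add atoms: none
Why: Chemoselective borane reduction of a carboxylic acid through its acyloxyborane is non-basic, so the C3 centre next to the carboxyl group is not epimerised, and the transient phenol borate is hydrolysed on work-up.

Compound list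
1 | 4-(benzyloxy)-3-methoxybenzaldehyde | COc1cc(C=O)ccc1OCc1ccccc1 | starting material
2 | methyl propiolate | C#CC(=O)OC | starting material
3 | methyl 3-(methylzincio)prop-2-ynoate | C[Zn]C#CC(=O)OC | intermediate
4 | methyl (4R)-4-[4-(benzyloxy)-3-methoxyphenyl]-4-hydroxybut-2-ynoate | COC(=O)C#C[C@H](O)c1ccc(OCc2ccccc2)c(OC)c1 | intermediate
5 | methyl (2Z,4S)-4-[4-(benzyloxy)-3-methoxyphenyl]-4-hydroxybut-2-enoate | COC(=O)/C=C\[C@H](O)c1ccc(OCc2ccccc2)c(OC)c1 | intermediate
6 | (5S)-5-[4-(benzyloxy)-3-methoxyphenyl]furan-2(5H)-one | O=C1C=C[C@@H](c2ccc(OCc3ccccc3)c(OC)c2)O1 | intermediate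
7 | 3,4-dimethoxybenzaldehyde | COc1ccc(C=O)cc1OC | starting material
8 | (trimethylsilyl)methanol | C[Si](C)(C)CO | starting material
9 | {[chloro(3,4-dimethoxyphenyl)methoxy]methyl}trimethylsilane (racemic) | COc1ccc(C(Cl)OC[Si](C)(C)C)cc1OC | intermediate
10 | (E)-(3,4-dimethoxybenzylidene)oxonium methylide (carbonyl ylide) | COc1ccc(/C=[O+]/[CH2-])cc1OC | intermediate
11 | (3S,3aR,6S,6aS)-3-[4-(benzyloxy)-3-methoxyphenyl]-6-(3,4-dimethoxyphenyl)tetrahydro-1H,3H-furo[3,4-c]furan-1-one | O=C1O[C@H](c3ccc(OCc4ccccc4)c(OC)c3)[C@H]2CO[C@H](c5ccc(OC)c(OC)c5)[C@@H]12 | intermediate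
12 | (3S,3aR,6S,6aS)-6-(3,4-dimethoxyphenyl)-3-(4-hydroxy-3-methoxyphenyl)tetrahydro-1H,3H-furo[3,4-c]furan-1-one | O=C1O[C@H](c3ccc(O)c(OC)c3)[C@H]2CO[C@H](c5ccc(OC)c(OC)c5)[C@@H]12 | intermediate
13 | (2S,3S,4R)-2-(3,4-dimethoxyphenyl)-4-(4-hydroxy-3-methoxybenzyl)tetrahydrofuran-3-carboxylic acid | COc1cc(C[C@H]2CO[C@H](c3ccc(OC)c(OC)c3)[C@H]2C(=O)O)ccc1O | intermediate
14 | [(2S,3R,4R)-2-(3,4-dimethoxyphenyl)-4-(4-hydroxy-3-methoxybenzyl)tetrahydrofuran-3-yl]methanol | COc1cc(C[C@H]2CO[C@H](c3ccc(OC)c(OC)c3)[C@H]2CO)ccc1O | target

Total step count: 6. Longest linear sequence: 5 (steps 1, 2, 4, 5, 6).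

Steps most likely to fail

Step 4. Fluoride may deprotonate the acidic γ-position of the butenolide. This would erode its configuration and divert it into vinylogous side reactions before the ylide is trapped. The fallback sets out from 4 and comes back at 11.
- Compound 4 is silylated (TIPSOTf, 2,6-lutidine, CH2Cl2) to methyl (4R)-4-[4-(benzyloxy)-3-methoxyphenyl]-4-[(triisopropylsilyl)oxy]but-2-ynoate F1.
- Semihydrogenation over Pd/CaCO3 poisoned with Pb(OAc)2 gives methyl (2Z,4S)-4-[4-(benzyloxy)-3-methoxyphenyl]-4-[(triisopropylsilyl)oxy]but-2-enoate F2.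
- In this open-chain Z-enoate, A(1,3) strain holds the γ C–H bond in the alkene plane, out of conjugation, so it is kinetically non-acidic.
- The ylide from 9 and CsF should add anti to the bulky silyloxy group (Felkin–Anh-type approach on the locked conformer, the same face as in 6). The product is methyl (2S,3S,4R)-4-{(S)-[4-(benzyloxy)-3-methoxyphenyl][(triisopropylsilyl)oxy]methyl}-2-(3,4-dimethoxyphenyl)tetrahydrofuran-3-carboxylate F3.
- TBAF buffered with AcOH in THF removes the silyl group, and the freed alcohol lactonises onto the cis ester to give 11.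

Step 5. Hydrogenolysis may run on into the benzylic C2–O1 bond and open the tetrahydrofuran ring, or it may stall before the lactone C–O bond is cleaved. The fallback sets out from 11 and comes back at 13.
- Hydrogenation in neutral EtOAc is stopped after debenzylation, and 12 is isolated.
- Compound 12 is then treated with NaBH4 in aqueous NaOH and THF.
- The phenoxide expels the carboxylate by 1,6-elimination to give the p-quinone methide (2S,3S,4R)-2-(3,4-dimethoxyphenyl)-4-[(3-methoxy-4-oxocyclohexa-2,5-dien-1-ylidene)methyl]tetrahydrofuran-3-carboxylic acid F4 (either alkene geometry, present as its carboxylate).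
- Hydride reduces F4 at the exocyclic carbon to give 13.
- The veratryl ring has no free phenol and cannot form a quinone methide, so the C2–O1 bond stays inert.

Step 3. The electron-rich α-chloro ether may ionise and undergo Friedel–Crafts self-condensation, or conversion may stay incomplete because water forms in the same flask. The fallback sets out from 7 and 8 and comes back at 9.
- Acetalisation (cat TsOH, toluene, Dean–Stark trap) gives the stable, purifiable 4-{bis[(trimethylsilyl)methoxy]methyl}-1,2-dimethoxybenzene F5.
- Anhydrous acetal–acyl chloride exchange (AcCl, cat ZnCl2, CH2Cl2, 0 °C) converts F5 into 9 just before use.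

Further compounds
F1 | step 4 | methyl (4R)-4-[4-(benzyloxy)-3-methoxyphenyl]-4-[(triisopropylsilyl)oxy]but-2-ynoate | COC(=O)C#C[C@H](O[Si](C(C)C)(C(C)C)C(C)C)c1ccc(OCc2ccccc2)c(OC)c1
F2 | step 4 | methyl (2Z,4S)-4-[4-(benzyloxy)-3-methoxyphenyl]-4-[(triisopropylsilyl)oxy]but-2-enoate | COC(=O)/C=C\[C@H](O[Si](C(C)C)(C(C)C)C(C)C)c1ccc(OCc2ccccc2)c(OC)c1
F3 | step 4 | methyl (2S,3S,4R)-4-{(S)-[4-(benzyloxy)-3-methoxyphenyl][(triisopropylsilyl)oxy]methyl}-2-(3,4-dimethoxyphenyl)tetrahydrofuran-3-carboxylate | COc1cc([C@@H](O[Si](C(C)C)(C(C)C)C(C)C)[C@H]2CO[C@H](c3ccc(OC)c(OC)c3)[C@H]2C(=O)OC)ccc1OCc1ccccc1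
F4 | step 5 | (2S,3S,4R)-2-(3,4-dimethoxyphenyl)-4-[(3-methoxy-4-oxocyclohexa-2,5-dien-1-ylidene)methyl]tetrahydrofuran-3-carboxylic acid | COC1=CC(=C[C@H]2CO[C@H](c3ccc(OC)c(OC)c3)[C@H]2C(=O)O)C=CC1=O
F5 | step 3 | 4-{bis[(trimethylsilyl)methoxy]methyl}-1,2-dimethoxybenzene | COc1ccc(C(OC[Si](C)(C)C)OC[Si](C)(C)C)cc1OC
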